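**Retrosynthetic overview**

1. Ring numbering used throughout: C1 (quaternary, CH3 + pyrone), C2 (CH–pentenyl), C3(CH3)–C4 (epoxide), C5(CH3)=C6H; β is the face of the C1 and C2 carbon substituents, α the face of the C1 methyl. The strategy rests on the cis pair of acyl-level carbons on C1 and C2 beside the C4 oxygen and the C5(CH3)=C6 alkene, which is the pattern of a 1-methoxy-3-silyloxydiene adduct of methylmaleic anhydride.
2. Epoxide (third ring) ⇐ trans-3,4-diol ⇐ C4 enone, by Rubottom oxidation at C3 and hydroxyl-directed reduction.
3. γ-Pyrone (second ring) ⇐ C1–CHO + dianion of methyl 2-methyl-3-oxopentanoate (aldol, oxidation, cyclisation, O-methylation).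
4. Pentenyl ⇐ C2–C≡CH (carboalumination/iodination, Negishi ethylation) ⇐ lactol ⇐ lactone from hydride opening of the anhydride at the C1 carbonyl.
5. Carbocycle (first ring) ⇐ [4+2] of silyloxydiene 5 with citraconic anhydride 6, forming C2–C3 and C6–C1; the diene comes from pentan-3-one and methyl formate.

Key step: step 4

Assumption 1: the face selection of an oxazaborolidinium catalyst on an anhydride cannot be derived safely in advance; the (S)-prolinol-derived catalyst is written, and its antipode is used if a trial run shows the opposite sense.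
Assumption 2: C3 (until step 19) and C4 (steps 6–18) are temporary centres; they are drawn as expected from the cycloaddition and from hydride attack anti to the C3 methyl, and any epimers converge at steps 18 and 19.

Step 1
Reactants: 1 pentan-3-one; 2 methyl formate
Product: 3 (Z)-1-hydroxy-2-methylpent-1-en-3-one (enol form of 2-methyl-3-oxopentanal)
Conditions: NaOMe, Et2O, 0 °C → rt; then aq. HCl
Reagents that add atoms: none
Why: Crossed Claisen formylation, in which the ketone enolate attacks the non-enolisable formate and the product is drained as its stabilised sodium enolate, so mono-formylation should be clean; no stereocentre is formed.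

Step 2
Reactants: 3 (Z)-1-hydroxy-2-methylpent-1-en-3-one
Product: 4 (E)-1-methoxy-2-methylpent-1-en-3-one
Conditions: Me2SO4, K2CO3, acetone, reflux
Reagents that add atoms: dimethyl sulfate COS(=O)(=O)OC
Why: Williamson-type O-alkylation of the β-keto aldehyde enolate with a hard sulfate electrophile (the α-carbon is already substituted) should give the vinylogous ester, which settles as the E isomer with OMe anti to the acyl carbon.

Step 3
Reactants: 4 (E)-1-methoxy-2-methylpent-1-en-3-one
Product: 5 (1E,3Z)-3-(tert-butyldimethylsilyloxy)-1-methoxy-2-methylpenta-1,3-diene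
Conditions: TBSOTf, Et3N, Et2O, 0 °C
Reagents that add atoms: tert-butyldimethylsilyl triflate CC(C)(C)[Si](C)(C)OS(=O)(=O)C(F)(F)F
Why: Soft enolisation of the ethyl ketone with a silyl triflate and an amine should give the Z silyl enol ether (methyl syn to OSi), which places the terminal methyl "outside" in the s-cis diene.

Step 4
Reactants: 5 (1E,3Z)-3-(tert-butyldimethylsilyloxy)-1-methoxy-2-methylpenta-1,3-diene; 6 citraconic anhydride
Product: 7 endo cis-fused anhydride cycloadduct (5-TBSO-7-methoxy-4,6,7a-trimethyl-3a,4,7,7a-tetrahydro-2-benzofuran-1,3-dione; anhydride ring, C3-Me and C6-OMe all β)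
Conditions: (S)-o-tolyl-CBS oxazaborolidine (20 mol%), Tf2NH (18 mol%), CH2Cl2, −78 °C
Reagents that add atoms: none
Why: Proposed new method: the cycloaddition itself is the precedented normal-demand Diels–Alder reaction of a 1-alkoxy-3-silyloxydiene with methylmaleic anhydride, concerted but asynchronous, with the nucleophilic methyl-bearing terminus of 5 bonding first to the unsubstituted anhydride carbon (C2–C3) and the methoxy terminus then closing on the methylated carbon (C6–C1); what is untested is running it under a chiral oxazaborolidinium Lewis acid, whose closest known use is on cyclic cis-diacyl dienophiles (quinones, maleimides) with 2-silyloxydienes. The six-membered carbocycle is closed by this intermolecular suprafacial/suprafacial [4+2] and is cis-fused to the anhydride because both bonds form on one face of the cyclic dienophile. C1 and C2 are therefore cis by necessity, and their absolute configuration is set by the catalyst, which binds an anhydride carbonyl and screens one face of the C=C bond. C3 and C6 follow from endo approach with both outside groups of the diene (C3-Me, C6-OMe) cis to the anhydride, but C6 is erased in step 5 and C3 in step 19, so only regiochemistry and dienophile face selection matter. Regiochemistry rests on the substrate (first bonding at the methylated carbon is sterically retarded whichever carbonyl is complexed), the TBS group replaces TMS to suppress silyl transfer to the catalyst, and the low temperature keeps the uncatalysed racemic pathway slow.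

Step 5
Reactants: 7 endo cis-fused anhydride cycloadduct
Product: 9 enone lactone, via hydroxy acid silyl enol ether 8 (not isolated)
Conditions: NaBH4, THF, 0 °C → rt; then 2 M HCl, THF, rt
Reagents that add atoms: none
Why: Borohydride reduction of an unsymmetrical succinic anhydride takes place at the carbonyl next to the more substituted carbon (here the C1 carbonyl), the γ-hydroxy acid lactonises on acidification, and the same acid (after destroying residual hydride) hydrolyses the silyl enol ether and eliminates methanol from the β-methoxy ketone to give the C4 enone, with the cis C1/C2 relationship untouched.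

Step 6
Reactants: 9 enone lactone
Product: 10 hydroxy lactone (C4–OH, expected β)
Conditions: NaBH4, CeCl3·7H2O, MeOH, −40 → −20 °C
Reagents that add atoms: none
Why: Luche reduction should give clean 1,2-reduction of the enone without touching the lactone, hydride being expected anti to the C3 methyl; the C4 centre is temporary.

Step 7
Reactants: 10 hydroxy lactone
Product: 11 TBS ether of the hydroxy lactone
Conditions: TBSOTf, 2,6-lutidine, CH2Cl2, −78 → 0 °C
Reagents that add atoms: tert-butyldimethylsilyl triflate CC(C)(C)[Si](C)(C)OS(=O)(=O)C(F)(F)F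
Why: Silyl ether formation with the triflate should overcome the hindrance of the doubly flanked allylic alcohol, and prompt silylation masks C4 for the organometallic steps and forestalls acyl migration from the lactone.

Step 8
Reactants: 11 TBS ether of the hydroxy lactone
Product: 12 lactol (C2–CH(OH)–O–CH2–C1, anomers)
Conditions: DIBAL-H (1.1 equiv), CH2Cl2, −78 °C; Rochelle salt
Reagents that add atoms: none
Why: Partial reduction of a γ-lactone with DIBAL-H at −78 °C stops at the stable aluminium hemiacetal, and the cis-fused lactol keeps C2 configurationally locked.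

Step 9
Reactants: 12 lactol
Product: 13 alkynyl alcohol (C2–C≡CH, C1–CH2OH)
Conditions: dimethyl (1-diazo-2-oxopropyl)phosphonate, K2CO3, MeOH, 0 °C → rt
Reagents that add atoms: dimethyl (1-diazo-2-oxopropyl)phosphonate COP(=O)(OC)C(=[N+]=[N-])C(C)=O
Why: Seyferth–Gilbert homologation with the Ohira–Bestmann reagent acts on the lactol as a masked aldehyde, giving the terminal alkyne and releasing the C1 hydroxymethyl group, while the low standing concentration of free aldehyde under mild carbonate conditions should limit epimerisation at C2.

Step 10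
Reactants: 13 alkynyl alcohol
Product: 15 (E)-vinyl iodide, via alkenylalane 14 (not isolated)
Conditions: Me3Al (4 equiv), Cp2ZrCl2 (0.3 equiv), H2O (1 equiv), CH2Cl2, −20 °C → rt; then I2, THF, −30 → 0 °C
Reagents that add atoms: trimethylaluminium C[Al](C)C; iodine II
Why: Zirconium-catalysed carboalumination (Negishi) adds Me–Al syn across the terminal alkyne with methyl on the internal carbon, the hydroxyl being carried as its aluminium alkoxide, and iodinolysis with retention fixes the E trisubstituted alkene (ring and iodine trans).

Step 11
Reactants: 15 (E)-vinyl iodide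
Product: 16 pentenyl alcohol (C2–(E)-pent-2-en-2-yl, C1–CH2OH)
Conditions: Et2Zn (3 equiv), Pd(dppf)Cl2 (5 mol%), THF, 50 °C
Reagents that add atoms: diethylzinc CC[Zn]CC
Why: Negishi sp2–sp3 cross-coupling proceeds with retention of alkene geometry, the wide-bite-angle ligand favouring reductive elimination over β-hydride elimination of the ethyl group.

Step 12
Reactants: 16 pentenyl alcohol
Product: 17 C1 aldehyde
Conditions: Dess–Martin periodinane, NaHCO3, CH2Cl2, 0 °C → rt
Reagents that add atoms: none
Why: Dess–Martin oxidation of the neopentyl primary alcohol should give an aldehyde that cannot enolise or epimerise because C1 is quaternary.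

Step 13
Reactants: 17 C1 aldehyde; 18 methyl 2-methyl-3-oxopentanoate
Product: 20 aldol adduct, via keto ester dianion 19 (not isolated)
Conditions: 18, NaH then n-BuLi, THF, 0 °C; then 17, −78 °C
Reagents that add atoms: none
Why: Aldol addition of a β-keto ester dianion, which reacts at its more basic γ-carbon with the non-enolisable aldehyde; the new chain centres form as a mixture and are all erased in steps 14 and 15.

Step 14
Reactants: 20 aldol adduct
Product: 21 β,δ-diketo ester
Conditions: Dess–Martin periodinane, CH2Cl2, rt
Reagents that add atoms: none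
Why: Dess–Martin oxidation of the secondary carbinol under near-neutral conditions should give the tricarbonyl chain without retro-aldol cleavage.

Step 15
Reactants: 21 β,δ-diketo ester
Product: 22 4-hydroxy-3,5-dimethyl-2-pyranone (C6 of the pyranone on ring C1)
Conditions: DBU, toluene, 60 °C; then aq. KHSO4
Reagents that add atoms: none
Why: Base-mediated cyclisation in which the enol oxygen of the C1-bound ketone attacks the ester carbonyl (6-exo-trig acyl substitution) with loss of methanol, the hindrance at C1 being tolerated because the nucleophile, not the electrophile, sits next to it.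

Step 16
Reactants: 22 4-hydroxy-3,5-dimethyl-2-pyranone
Product: 23 2-methoxy-3,5-dimethyl-4-pyranone (C4–OTBS retained)
Conditions: MeOTf, CH2Cl2, rt; then aq. NaHCO3
Reagents that add atoms: methyl triflate COS(=O)(=O)C(F)(F)F
Why: Hard O-methylation of the neutral hydroxy-pyranone at the lactone carbonyl oxygen gives a 2-methoxy-4-hydroxypyrylium salt that loses a proton on basic work-up to the α-methoxy-γ-pyrone.

Step 17
Reactants: 23 2-methoxy-4-pyranone TBS ether
Product: 24 allylic alcohol
Conditions: TBAF, THF, 0 → 40 °C
Reagents that add atoms: none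
Why: Fluoride-mediated desilylation should free the C4 alcohol without affecting the pyrone or the alkenes.

Step 18
Reactants: 24 allylic alcohol
Product: 25 enone pyrone
Conditions: Dess–Martin periodinane, NaHCO3, CH2Cl2, rt
Reagents that add atoms: none
Why: Dess–Martin oxidation of the allylic alcohol restores the C4 enone and erases the temporary C4 centre.

Step 19
Reactants: 25 enone pyrone
Product: 26 TMS dienol ether (C3=C4(OTMS)–C5=C6)
Conditions: LiHMDS, TMSCl, Et3N, THF, −78 °C
Reagents that add atoms: chlorotrimethylsilane C[Si](C)(C)Cl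
Why: Kinetic enolisation with in-situ O-silylation, C3–H being the only enolisable position of the enone because C1 is quaternary, gives the cross-conjugated silyloxydiene and erases C3; a silyl triflate is avoided so that the pyrone carbonyl is not activated.

Step 20
Reactants: 26 TMS dienol ether
Product: 28 α′-hydroxy enone, via silyloxy epoxide 27 (not isolated)
Conditions: DMDO (1.1 equiv, acetone), CH2Cl2, −78 °C; then aq. citric acid, THF, 0 °C
Reagents that add atoms: dimethyldioxirane CC1(C)OO1
Why: Rubottom oxidation, in which the dioxirane should epoxidise the electron-rich tetrasubstituted silyl enol ether much faster than the pentenyl alkene and from the α face, anti to the β pentenyl on C2 and the β pyrone on C1, so that acid opening of the silyloxy epoxide sets C3 with OH α and CH3 β.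

Step 21
Reactants: 28 α′-hydroxy enone
Product: 29 trans-3,4-diol (C3–OH α, C4–OH β)
Conditions: Me4NBH(OAc)3, MeCN–AcOH, −30 → 0 °C
Reagents that add atoms: none
Why: Hydroxyl-directed triacetoxyborohydride reduction, in which the tertiary alcohol exchanges onto boron and delivers hydride intramolecularly to the α face of the neighbouring carbonyl, should give the trans-diol and leave the pyrone untouched.

Step 22
Reactants: 29 trans-3,4-diol
Product: 31 target CNP0352631.1, via C4 mesylate 30 (not isolated)
Conditions: Ms2O, Et3N, CH2Cl2, −30 °C; then DBU, −30 °C → rt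
Reagents that add atoms: none
Why: Selective sulfonylation of the secondary allylic alcohol (chloride-free to avoid an allylic chloride) followed by intramolecular Williamson closure by the tertiary oxygen with inversion at C4 gives the α-epoxide, whose face is dictated by the C3 oxygen.

**Compound list**

1 | pentan-3-one | CCC(=O)CC | starting material
2 | methyl formate | COC=O | starting material
3 | (Z)-1-hydroxy-2-methylpent-1-en-3-one | CCC(=O)/C(C)=C\O | intermediate
4 | (E)-1-methoxy-2-methylpent-1-en-3-one | CCC(=O)/C(C)=C/OC | intermediate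
5 | (1E,3Z)-3-(tert-butyldimethylsilyloxy)-1-methoxy-2-methylpenta-1,3-diene | CO/C=C(C)/C(O[Si](C)(C)C(C)(C)C)=C/C | intermediate
6 | citraconic anhydride | CC1=CC(=O)OC1=O | starting material
7 | endo cis-fused anhydride cycloadduct (TBS enol ether, C6-OMe and C3-Me β) | CO[C@@H]1C(C)=C(O[Si](C)(C)C(C)(C)C)[C@H](C)[C@@H]2C(=O)OC(=O)[C@]12C | intermediate
8 | hydroxy acid silyl enol ether (C2–CO2H, C1–CH2OH cis; not isolated) | OC(=O)[C@H]1[C@@H](C)C(O[Si](C)(C)C(C)(C)C)=C(C)[C@@H](OC)[C@@]1(C)CO | intermediate
9 | enone lactone (cis-fused γ-lactone C2–C(=O)–O–CH2–C1, C4 ketone, C5=C6) | O=C2[C@H]1[C@@H](C)C(=O)C(C)=C[C@@]1(C)CO2 | intermediate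
10 | hydroxy lactone (C4–OH β) | O=C2[C@H]1[C@@H](C)[C@@H](O)C(C)=C[C@@]1(C)CO2 | intermediate
11 | TBS ether of the hydroxy lactone | O=C2[C@H]1[C@@H](C)[C@@H](O[Si](C)(C)C(C)(C)C)C(C)=C[C@@]1(C)CO2 | intermediate
12 | lactol (anomeric mixture) | OC2[C@H]1[C@@H](C)[C@@H](O[Si](C)(C)C(C)(C)C)C(C)=C[C@@]1(C)CO2 | intermediate
13 | alkynyl alcohol | C#C[C@H]1[C@@H](C)[C@@H](O[Si](C)(C)C(C)(C)C)C(C)=C[C@@]1(C)CO | intermediate
14 | alkenyl(dimethyl)alane, O-dimethylaluminium alkoxide (not isolated) | C[Al](C)/C=C(\C)[C@H]1[C@@H](C)[C@@H](O[Si](C)(C)C(C)(C)C)C(C)=C[C@@]1(C)CO[Al](C)C | intermediate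
15 | (E)-vinyl iodide | I/C=C(\C)[C@H]1[C@@H](C)[C@@H](O[Si](C)(C)C(C)(C)C)C(C)=C[C@@]1(C)CO | intermediate
16 | pentenyl alcohol | CC/C=C(\C)[C@H]1[C@@H](C)[C@@H](O[Si](C)(C)C(C)(C)C)C(C)=C[C@@]1(C)CO | intermediate
17 | C1 aldehyde | CC/C=C(\C)[C@H]1[C@@H](C)[C@@H](O[Si](C)(C)C(C)(C)C)C(C)=C[C@@]1(C)C=O | intermediate
18 | methyl 2-methyl-3-oxopentanoate | CCC(=O)C(C)C(=O)OC | starting material
19 | sodium lithium dianion of 18 (not isolated) | C[CH-]C([O-])=C(C)C(=O)OC.[Na+].[Li+] | intermediate
20 | aldol adduct (δ-hydroxy-β-keto ester, mixture at the three chain centres) | CC/C=C(\C)[C@H]1[C@@H](C)[C@@H](O[Si](C)(C)C(C)(C)C)C(C)=C[C@@]1(C)C(O)C(C)C(=O)C(C)C(=O)OC | intermediate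
21 | β,δ-diketo ester (chain centres unspecified) | CC/C=C(\C)[C@H]1[C@@H](C)[C@@H](O[Si](C)(C)C(C)(C)C)C(C)=C[C@@]1(C)C(=O)C(C)C(=O)C(C)C(=O)OC | intermediate
22 | 4-hydroxy-3,5-dimethyl-2-pyranone | CC/C=C(\C)[C@H]1[C@@H](C)[C@@H](O[Si](C)(C)C(C)(C)C)C(C)=C[C@@]1(C)c1oc(=O)c(C)c(O)c1C | intermediate
23 | 2-methoxy-3,5-dimethyl-4-pyranone, C4–OTBS | CC/C=C(\C)[C@H]1[C@@H](C)[C@@H](O[Si](C)(C)C(C)(C)C)C(C)=C[C@@]1(C)c1oc(OC)c(C)c(=O)c1C | intermediate
24 | allylic alcohol | CC/C=C(\C)[C@H]1[C@@H](C)[C@@H](O)C(C)=C[C@@]1(C)c1oc(OC)c(C)c(=O)c1C | intermediate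
25 | enone pyrone | CC/C=C(\C)[C@H]1[C@@H](C)C(=O)C(C)=C[C@@]1(C)c1oc(OC)c(C)c(=O)c1C | intermediate
26 | TMS dienol ether | CC/C=C(\C)[C@H]1C(C)=C(O[Si](C)(C)C)C(C)=C[C@@]1(C)c1oc(OC)c(C)c(=O)c1C | intermediate
27 | silyloxy epoxide (α-epoxide, not isolated) | CC/C=C(\C)[C@H]1[C@]2(C)O[C@]2(O[Si](C)(C)C)C(C)=C[C@@]1(C)c1oc(OC)c(C)c(=O)c1C | intermediate
28 | α′-hydroxy enone (C3–OH α, C3–CH3 β) | CC/C=C(\C)[C@H]1[C@](C)(O)C(=O)C(C)=C[C@@]1(C)c1oc(OC)c(C)c(=O)c1C | intermediate
29 | trans-3,4-diol (C3–OH α, C4–OH β) | CC/C=C(\C)[C@H]1[C@](C)(O)[C@@H](O)C(C)=C[C@@]1(C)c1oc(OC)c(C)c(=O)c1C | intermediate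
30 | C4 mesylate (not isolated) | CC/C=C(\C)[C@H]1[C@](C)(O)[C@@H](OS(C)(=O)=O)C(C)=C[C@@]1(C)c1oc(OC)c(C)c(=O)c1C | intermediate
31 | CNP0352631.1 | CC/C=C(\C)[C@H]1[C@]2(C)O[C@@H]2C(C)=C[C@@]1(C)c1oc(OC)c(C)c(=O)c1C | target

**Step count**

Total: 22 steps. Longest linear sequence: 22 steps, from pentan-3-one (1) to 31; compounds 2, 6 and 18 enter as commercial materials.

**Steps most likely to fail**

Step 4 (proposed new method). The catalyst may select the dienophile face poorly or in an unpredictable sense on an anhydride. Silyl transfer from the diene may also generate an achiral silyl Lewis acid that runs a racemic background reaction, and complexation at the less hindered carbonyl may erode regiocontrol. The fallback uses known chemistry and sets out from 5 and 6. Without catalyst (toluene, 25–50 °C) the same endo cycloaddition gives racemic cycloadduct F1. The conditions of step 5 take it through racemic hydroxy acid silyl enol ether F2 to racemic enone lactone F3. F3 is resolved by preparative chromatography on a chiral stationary phase (SFC), and the required enantiomer rejoins the route as 9.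

Step 10. Methylalumination may be slow and poorly regioselective because the alkyne sits on a carbon flanked by the quaternary C1 and the substituted C3. The fallback sets out from lactone 11. n-Propyllithium (1.05 equiv, THF, −78 °C) adds once to the lactone and gives propyl ketone F4, in equilibrium with its cyclic hemiketal. TESCl/imidazole traps the open form as TES ether F5. KHMDS then PhNTf2 (THF, −78 °C) enolises towards the unhindered CH2 and, because the acyl substituent is bulky, gives the Z enolate and hence (Z)-enol triflate F6 with ethyl cis to oxygen. Me2CuLi replaces the triflate by methyl with retention and gives the TES-protected pentenyl compound F7. AcOH/THF/H2O removes the primary TES group, and the route is rejoined at 16.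

Step 20. The dioxirane may also epoxidise the pentenyl alkene, and a small oxidant may discriminate poorly between the α and β faces. The fallback sets out from enone 25. KHMDS (THF, −78 °C) gives potassium dienolate F8, which is hydroxylated directly with the bulky 2-(phenylsulfonyl)-3-phenyloxaziridine. This oxidant does not touch isolated alkenes and should respond more strongly to the β-face shielding. Aqueous work-up rejoins the route at 28.

**Further compounds**

F1 | step 4 | racemic cycloadduct (rac-7, one enantiomer drawn) | CO[C@@H]1C(C)=C(O[Si](C)(C)C(C)(C)C)[C@H](C)[C@@H]2C(=O)OC(=O)[C@]12C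
F2 | step 4 | racemic hydroxy acid silyl enol ether (rac-8, one enantiomer drawn, not isolated) | OC(=O)[C@H]1[C@@H](C)C(O[Si](C)(C)C(C)(C)C)=C(C)[C@@H](OC)[C@@]1(C)CO
F3 | step 4 | racemic enone lactone (rac-9, one enantiomer drawn) | O=C2[C@H]1[C@@H](C)C(=O)C(C)=C[C@@]1(C)CO2
F4 | step 10 | propyl ketone (C2–C(=O)Pr, C1–CH2OH) | CCCC(=O)[C@H]1[C@@H](C)[C@@H](O[Si](C)(C)C(C)(C)C)C(C)=C[C@@]1(C)CO
F5 | step 10 | TES ether of the propyl ketone | CCCC(=O)[C@H]1[C@@H](C)[C@@H](O[Si](C)(C)C(C)(C)C)C(C)=C[C@@]1(C)CO[Si](CC)(CC)CC
F6 | step 10 | (Z)-enol triflate | CC/C=C(\OS(=O)(=O)C(F)(F)F)[C@H]1[C@@H](C)[C@@H](O[Si](C)(C)C(C)(C)C)C(C)=C[C@@]1(C)CO[Si](CC)(CC)CC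
F7 | step 10 | TES-protected pentenyl compound | CC/C=C(\C)[C@H]1[C@@H](C)[C@@H](O[Si](C)(C)C(C)(C)C)C(C)=C[C@@]1(C)CO[Si](CC)(CC)CC
F8 | step 20 | potassium dienolate of 25 | CC/C=C(\C)[C@H]1C(C)=C([O-])C(C)=C[C@@]1(C)c1oc(OC)c(C)c(=O)c1C.[K+]
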